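**Retrosynthetic overview**

1. The target is the C15 acetate of isocupressic acid, so the last steps are cleavage of the C19 ester and acetylation of O15. The side chain (C11–C16, the E-alkene and O15) is carried intact from geraniol.
2. Ring A is cut at C1–C2 and C3–C4: phenyl vinyl sulfone supplies C2–C3 and is stitched between C4 and C1. The same operation first closes ring B at C5–C10, so the precursor is the acyclic aldehyde–enoate 17.
3. Enabling feature: ring A contains the array C1–C10–C5–C4–C19 in which C10 and C4 are α-carbons (to a C1 aldehyde and to the C19 carboxyl) and C5 is β to C19. C10 is quaternary, so once ring B is closed the C1 aldehyde cannot enolise and serves only as acceptor for C2.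
4. The one controlling stereocentre of 17 (C9) is set by an enamine-catalysed Michael addition of propanal to a nitroalkene. The nitro group then lets C8 take up the C7–C5 chain and is converted into the C8=C17 methylene.
5. Ring order: ring B (C5–C10), then ring A (C3–C4, C1–C2), in one pot; the sulfonyl group is removed in the two steps that follow.

Key step: step 10

Assumption: labdane numbering is used for all intermediates; C10 of 9–17 is drawn as the syn isomer from step 4 but is enolised in step 10, and C8 of 12 and 14, C1/C2 of 20 and C2 of 22 are epimer mixtures that are erased later.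

**Route**

Step 1
Reactants: 1 geraniol
Product: 2 geranyl tert-butyldiphenylsilyl (TBDPS) ether
Conditions: TBDPSCl, imidazole, DMF, 0 °C to rt
Reagents that add atoms: tert-butylchlorodiphenylsilane, CC(C)(C)[Si](Cl)(c1ccccc1)c1ccccc1
Why: Silylation of the primary allylic alcohol (substitution at silicon) gives an ether that should survive the acidic, basic and reducing steps up to step 13.

Step 2
Reactants: 2 geranyl TBDPS ether
Product: 4 (4E)-6-[(tert-butyldiphenylsilyl)oxy]-4-methylhex-4-enal, via 6,7-epoxide 3 (not isolated)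
Conditions: mCPBA, NaHCO3, CH2Cl2, −20 °C; then H5IO6, THF/Et2O, 0 °C
Reagents that add atoms: mCPBA, OOC(=O)c1cccc(Cl)c1; water (from H5IO6), O
Why: Epoxidation should occur at the 6,7-alkene, which is more electron-rich than the 2,3-alkene next to the silyloxy group, and periodic acid cleavage of the epoxide (hydrolysis, then glycol cleavage) should give the C9 aldehyde and acetone.

Step 3
Reactants: 4 the C9 aldehyde; 5 nitromethane
Product: 7 tert-butyl{[(2E,6E)-3-methyl-7-nitrohepta-2,6-dien-1-yl]oxy}diphenylsilane, via nitro alcohol 6 (not isolated)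
Conditions: MeNO2 (excess), Et3N (cat.), 0 °C to rt; then MsCl, Et3N, CH2Cl2, −20 to 0 °C
Reagents that add atoms: none
Why: Henry (nitro-aldol) addition followed by mesylation and E1cB elimination should give the conjugated nitroalkene as its more stable E isomer.

Step 4
Reactants: 7 the nitroalkene; 8 propanal
Product: 10 (2R,3R,6E)-8-[(tert-butyldiphenylsilyl)oxy]-1,1-dimethoxy-2,6-dimethyl-3-(nitromethyl)oct-6-ene, via nitro aldehyde 9 (not isolated)
Conditions: 8 (3 equiv), (S)-α,α-diphenylprolinol trimethylsilyl ether (10 mol %), 4-nitrophenol (10 mol %), toluene, 0 °C to rt; then HC(OMe)3, MeOH, camphorsulfonic acid (cat.), rt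
Reagents that add atoms: trimethyl orthoformate, COC(OC)OC
Why: Enamine-catalysed asymmetric Michael addition of an aldehyde to a nitroalkene: the E-enamine of propanal reacts on the face not shielded by the diphenyl(silyloxy)methyl group of the (S)-catalyst, which sets C9 (and C10, syn), and acetalisation in the same pot masks C1.

Step 5
Reactants: 10 the nitro acetal; 11 acrolein
Product: 12 the nitro aldehyde in which C8 carries NO2 and the CH2CH2CHO chain (C7, C6, C5)
Conditions: 11 (1.2 equiv), tetramethylguanidine (10 mol %), MeCN, −20 to 0 °C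
Reagents that add atoms: none
Why: Base-catalysed Michael addition of the primary nitroalkane (as nitronate) to acrolein should attach C7–C5 to C8; the new C8 centre is not controlled and is removed in step 7.

Step 6
Reactants: 12 the nitro aldehyde; 13 methyl 2-(triphenylphosphoranylidene)propanoate
Product: 14 the nitro (E)-2-methyl-enoate
Conditions: 13 (1.3 equiv), CH2Cl2, rt
Reagents that add atoms: none
Why: Wittig olefination with a stabilised ylide should give the E-trisubstituted enoate and so installs C4, C18 and C19.

Step 7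
Reactants: 14 the nitro enoate
Product: 15 the C8 ketone
Conditions: NaOMe, MeOH, 0 °C; then aq. TiCl3, NH4OAc (pH 5–6), THF/H2O, 0 °C to rt
Reagents that add atoms: water, O
Why: Reductive Nef reaction: the sodium nitronate is reduced by TiCl3 to the imine, which hydrolyses to the ketone in a buffered medium that should spare the acetal, the silyl ether and the C9 centre.

Step 8
Reactants: 15 the C8 ketone
Product: 16 the C8 methylene compound (C8=C17)
Conditions: Cp2Ti(μ-Cl)(μ-CH2)AlMe2 (Tebbe reagent, 1.2 equiv), pyridine (cat.), THF/toluene, −40 to 0 °C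
Reagents that add atoms: Tebbe reagent, C[Al-]1(C)C[Ti](C2C=CC=C2)(C2C=CC=C2)[Cl+]1
Why: Tebbe methylenation (titanium methylidene, [2+2] addition and cycloreversion) should convert the ketone, not the slower ester, under non-basic conditions that should leave C9 intact.

Step 9
Reactants: 16 the C8 methylene acetal
Product: 17 the acyclic aldehyde–enoate (C1 aldehyde, C10–H, C9 side chain, C8=C17, C5=C4 enoate)
Conditions: pyridinium p-toluenesulfonate (cat.), acetone/H2O, 50 °C
Reagents that add atoms: water, O
Why: Mild acid-catalysed acetal hydrolysis should free the C1 aldehyde; epimerisation at C10 is of no concern because C10 is enolised in the next step.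

Step 10
Reactants: 17 the acyclic aldehyde–enoate; 18 phenyl vinyl sulfone
Product: 21 methyl 15-[(tert-butyldiphenylsilyl)oxy]-2-(phenylsulfonyl)labda-1,8(17),13E-trien-19-oate, via ester enolate 19 (not isolated), via acetoxy sulfone 20 (not isolated)
Conditions: KOtBu (1.1 equiv), THF (0.01 M), −78 to −20 °C; then 18 (1.2 equiv), −78 to 0 °C; then Ac2O, 0 °C; then DBU, rt
Reagents that add atoms: none
Why: KOtBu deprotonates only C10–H of the aldehyde, and the C10 enolate adds 6-exo-trig to C5 of the E-enoate (ring B, C5–C10); the C4 ester enolate so formed adds to the β-carbon of 18 (C3–C4), and the C2 sulfonyl carbanion closes ring A by 6-exo-trig addition to the C1 aldehyde (C1–C2), after which acetylation and DBU-induced E1cB elimination give the vinyl sulfone. The closest known reaction type is the tandem Michael–Michael–ring-closure annulation of an enolate with two acceptors, ended here by the carbanion–aldehyde addition of a Julia olefination. C10 and C5 are set in a chair transition state in which the C9 side chain and the enoate are equatorial and C9–H eclipses the enolate double bond (least 1,3-allylic strain), which should put the C10 methyl cis to the C9 chain and trans to H5 (trans ring fusion). C4 is set by attack of 18 on the enolate face anti to the quaternary C10 with C5–H in the enolate plane, which should place the ester axial, cis to the C10 methyl. The step needs C10 to be the only site enolised (the aldehyde α-H is the most acidic, and after ring B closure C10 is quaternary so C1 can act only as acceptor) and ring B to close before 18 arrives, which the order of addition and high dilution secure. The C1 and C2 centres of 20 are erased in the elimination.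

Step 11
Reactants: 21 the vinyl sulfone
Product: 22 methyl 15-[(tert-butyldiphenylsilyl)oxy]-2-(phenylsulfonyl)labda-8(17),13E-dien-19-oate
Conditions: NaBH4, EtOH/THF, 0 °C to rt
Reagents that add atoms: none
Why: Conjugate reduction of the α,β-unsaturated sulfone by borohydride should leave the isolated alkenes and the hindered ester untouched; the C2 centre is not controlled and is removed in step 12.

Step 12
Reactants: 22 the sulfone
Product: 23 methyl 15-[(tert-butyldiphenylsilyl)oxy]labda-8(17),13E-dien-19-oate
Conditions: 6% Na/Hg, Na2HPO4, MeOH/THF, −20 °C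
Reagents that add atoms: none
Why: Reductive desulfonylation (electron transfer, C–S cleavage, protonation) removes the activating group and leaves C2 as CH2.

Step 13
Reactants: 23 the silyl ether methyl ester
Product: 24 methyl isocupressate
Conditions: Bu4NF, THF, rt
Reagents that add atoms: none
Why: Fluoride-induced desilylation should free the C15 alcohol without touching the alkenes or the ester.

Step 14
Reactants: 24 methyl isocupressate
Product: 25 isocupressic acid
Conditions: NaSEt, DMF, 110 °C; then aq. HCl to pH 3
Reagents that add atoms: none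
Why: SN2 dealkylation by thiolate at the methyl carbon should cleave the axial, neopentyl-type ester whose carbonyl is too shielded for saponification.

Step 15
Reactants: 25 isocupressic acid
Product: 26 15-acetoxyisocupressic acid
Conditions: Ac2O, pyridine, DMAP (cat.), CH2Cl2, 0 °C; aq. NaHCO3 then dilute citric acid work-up
Reagents that add atoms: acetic anhydride, CC(=O)OC(C)=O
Why: Acylation of the primary allylic alcohol; any mixed anhydride formed at the hindered C19 acid should hydrolyse on aqueous work-up.

**Compound list**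

1 | geraniol | CC(C)=CCC/C(C)=C/CO | starting material
2 | geranyl TBDPS ether | CC(C)=CCC/C(C)=C/CO[Si](c1ccccc1)(c1ccccc1)C(C)(C)C | intermediate
3 | 6,7-epoxygeranyl TBDPS ether (racemic epoxide) | CC1(C)OC1CC/C(C)=C/CO[Si](c1ccccc1)(c1ccccc1)C(C)(C)C | intermediate
4 | (4E)-6-[(tert-butyldiphenylsilyl)oxy]-4-methylhex-4-enal | O=CCC/C(C)=C/CO[Si](c1ccccc1)(c1ccccc1)C(C)(C)C | intermediate
5 | nitromethane | C[N+](=O)[O-] | starting material
6 | (5E)-7-[(tert-butyldiphenylsilyl)oxy]-5-methyl-1-nitrohept-5-en-2-ol (racemic) | [O-][N+](=O)CC(O)CC/C(C)=C/CO[Si](c1ccccc1)(c1ccccc1)C(C)(C)C | intermediate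
7 | tert-butyl{[(2E,6E)-3-methyl-7-nitrohepta-2,6-dien-1-yl]oxy}diphenylsilane | [O-][N+](=O)/C=C/CC/C(C)=C/CO[Si](c1ccccc1)(c1ccccc1)C(C)(C)C | intermediate
8 | propanal | CCC=O | starting material
9 | (2R,3R,6E)-8-[(tert-butyldiphenylsilyl)oxy]-2,6-dimethyl-3-(nitromethyl)oct-6-enal | O=C[C@H](C)[C@H](C[N+](=O)[O-])CC/C(C)=C/CO[Si](c1ccccc1)(c1ccccc1)C(C)(C)C | intermediate
10 | dimethyl acetal of 9 | COC(OC)[C@H](C)[C@H](C[N+](=O)[O-])CC/C(C)=C/CO[Si](c1ccccc1)(c1ccccc1)C(C)(C)C | intermediate
11 | acrolein | C=CC=O | starting material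
12 | nitro aldehyde (C8 bears NO2 and the C7–C5 chain ending in CHO; C8 epimers) | COC(OC)[C@H](C)[C@H](C(CCC=O)[N+](=O)[O-])CC/C(C)=C/CO[Si](c1ccccc1)(c1ccccc1)C(C)(C)C | intermediate
13 | methyl 2-(triphenylphosphoranylidene)propanoate | COC(=O)C(C)=P(c1ccccc1)(c1ccccc1)c1ccccc1 | starting material
14 | nitro (E)-2-methyl-enoate (C8 epimers) | COC(OC)[C@H](C)[C@H](C(CC/C=C(\C)C(=O)OC)[N+](=O)[O-])CC/C(C)=C/CO[Si](c1ccccc1)(c1ccccc1)C(C)(C)C | intermediate
15 | C8 ketone | COC(OC)[C@H](C)[C@H](C(=O)CC/C=C(\C)C(=O)OC)CC/C(C)=C/CO[Si](c1ccccc1)(c1ccccc1)C(C)(C)C | intermediate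
16 | C8 methylene acetal | COC(OC)[C@H](C)[C@H](C(=C)CC/C=C(\C)C(=O)OC)CC/C(C)=C/CO[Si](c1ccccc1)(c1ccccc1)C(C)(C)C | intermediate
17 | acyclic aldehyde–enoate (key-step precursor) | O=C[C@H](C)[C@H](C(=C)CC/C=C(\C)C(=O)OC)CC/C(C)=C/CO[Si](c1ccccc1)(c1ccccc1)C(C)(C)C | intermediate
18 | phenyl vinyl sulfone | C=CS(=O)(=O)c1ccccc1 | starting material
19 | potassium C4 ester enolate of the monocyclic (ring B) aldehyde ester | C=C1CC[C@@H](C(C)=C([O-])OC)[C@](C)(C=O)[C@H]1CC/C(C)=C/CO[Si](c1ccccc1)(c1ccccc1)C(C)(C)C.[K+] | intermediate
20 | methyl 1-acetoxy-15-[(tert-butyldiphenylsilyl)oxy]-2-(phenylsulfonyl)labda-8(17),13E-dien-19-oate (C1/C2 epimers) | C=C1CC[C@@H]2[C@](C)(C(OC(C)=O)C(S(=O)(=O)c3ccccc3)C[C@]2(C)C(=O)OC)[C@H]1CC/C(C)=C/CO[Si](c1ccccc1)(c1ccccc1)C(C)(C)C | intermediate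
21 | methyl 15-[(tert-butyldiphenylsilyl)oxy]-2-(phenylsulfonyl)labda-1,8(17),13E-trien-19-oate (C4, C5, C9, C10 as in the target) | C=C1CC[C@@H]2[C@](C)(C=C(S(=O)(=O)c3ccccc3)C[C@]2(C)C(=O)OC)[C@H]1CC/C(C)=C/CO[Si](c1ccccc1)(c1ccccc1)C(C)(C)C | intermediate
22 | methyl 15-[(tert-butyldiphenylsilyl)oxy]-2-(phenylsulfonyl)labda-8(17),13E-dien-19-oate (C2 epimers) | C=C1CC[C@@H]2[C@](C)(CC(S(=O)(=O)c3ccccc3)C[C@]2(C)C(=O)OC)[C@H]1CC/C(C)=C/CO[Si](c1ccccc1)(c1ccccc1)C(C)(C)C | intermediate
23 | methyl 15-[(tert-butyldiphenylsilyl)oxy]labda-8(17),13E-dien-19-oate | C=C1CC[C@@H]2[C@](C)(CCC[C@]2(C)C(=O)OC)[C@H]1CC/C(C)=C/CO[Si](c1ccccc1)(c1ccccc1)C(C)(C)C | intermediate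
24 | methyl isocupressate | C=C1CC[C@@H]2[C@](C)(CCC[C@]2(C)C(=O)OC)[C@H]1CC/C(C)=C/CO | intermediate
25 | isocupressic acid | C=C1CC[C@@H]2[C@](C)(CCC[C@]2(C)C(=O)O)[C@H]1CC/C(C)=C/CO | intermediate
26 | 15-acetoxyisocupressic acid | C=C1CC[C@@H]2[C@](C)(CCC[C@]2(C)C(=O)O)[C@H]1CC/C(C)=C/COC(C)=O | target

**Step count and risks**

Total step count: 15. Longest linear sequence: 15 steps (geraniol to the target).

Steps most likely to fail:

Step 10. The ring B Michael addition may show poor facial selectivity at C10 (it depends on the enolate geometry). Proton transfer may also quench the C4 ester enolate before it captures the sulfone, or the sulfone may oligomerise. The fallback sets out from 17 and separates the two events. Ring B is closed alone with catalytic KOtBu in tBuOH/THF to the neutral monocyclic aldehyde ester F1. Its C10 epimers are separated, and the unwanted one is recycled by retro-Michael/Michael equilibration. F1 is then deprotonated at C4 with lithium 2,2,6,6-tetramethylpiperidide at −78 °C (the C1 aldehyde is now non-enolisable and neopentyl), and treated with 18, Ac2O and DBU. This returns to the route at 21.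

Step 11. Hydride delivery to the hindered β-carbon of the vinyl sulfone may be slow or incomplete, and the double bond may migrate in the basic medium. The fallback sets out from 17 and avoids the vinyl sulfone. The key step is quenched with NH4Cl before acetylation to give the hydroxy sulfone F2. SmI2/HMPA in THF/MeOH removes the sulfonyl group to give the C1 alcohol F3 (the free hydroxyl should disfavour Julia-type elimination). NaH, CS2 and MeI give the xanthate F4. Barton–McCombie deoxygenation (Bu3SnH, AIBN, toluene, 80 °C) then returns to the route at 23.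

Step 8. The Lewis acidic titanium–aluminium reagent may enolise the α-branched ketone with loss of configuration at C9, or may also methylenate the ester. The fallback sets out from 15. The organocerium reagent from Me3SiCH2Li and CeCl3 (THF, −78 °C) adds to the ketone to give the hydroxysilane F5. Peterson elimination (KH, THF, 0 °C) returns to the route at 16.

Further compounds
F1 | step 10 | monocyclic (ring B) aldehyde ester, C4 epimers | C=C1CC[C@@H](C(C)C(=O)OC)[C@](C)(C=O)[C@H]1CC/C(C)=C/CO[Si](c1ccccc1)(c1ccccc1)C(C)(C)C
F2 | step 11 | methyl 15-[(tert-butyldiphenylsilyl)oxy]-1-hydroxy-2-(phenylsulfonyl)labda-8(17),13E-dien-19-oate, C1/C2 epimers | C=C1CC[C@@H]2[C@](C)(C(O)C(S(=O)(=O)c3ccccc3)C[C@]2(C)C(=O)OC)[C@H]1CC/C(C)=C/CO[Si](c1ccccc1)(c1ccccc1)C(C)(C)C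
F3 | step 11 | methyl 15-[(tert-butyldiphenylsilyl)oxy]-1-hydroxylabda-8(17),13E-dien-19-oate, C1 epimers | C=C1CC[C@@H]2[C@](C)(C(O)CC[C@]2(C)C(=O)OC)[C@H]1CC/C(C)=C/CO[Si](c1ccccc1)(c1ccccc1)C(C)(C)C
F4 | step 11 | S-methyl xanthate of F3 | C=C1CC[C@@H]2[C@](C)(C(OC(=S)SC)CC[C@]2(C)C(=O)OC)[C@H]1CC/C(C)=C/CO[Si](c1ccccc1)(c1ccccc1)C(C)(C)C
F5 | step 8 | C8 hydroxy (trimethylsilyl)methyl adduct of 15, C8 epimers | COC(OC)[C@H](C)[C@H](C(O)(C[Si](C)(C)C)CC/C=C(\C)C(=O)OC)CC/C(C)=C/CO[Si](c1ccccc1)(c1ccccc1)C(C)(C)C
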